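The earlier runs and the new flask were computed with constants of no real substance; noise was put on by code.

In a one-step world, G + D giving J, product appears at full speed from the start. Green did not behave so: J stood at 1% after 4.00 min and 19% after 20.0 min. That lag fits the steps under discussion, where G first becomes L and L then takes a second D to give J.

| flask | G | D | remark | time |
|---|---|---|---|---|
| green | 0.089 M | 0.84 M | run made earlier |  |
| violet | 0.38 M | 0.84 M | run made earlier |  |
| teal | 1.3 M | 0.84 M | run made earlier |  |
| zeta | 0.10 M | 0.840 M |  | 80 min |
| delta | 0.20 M | 0.840 M |  | 80 min |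
| gamma | 0.40 M | 0.840 M |  | 80 min |
| epsilon | 0.80 M | 0.840 M |  | 80 min |
| alpha | 1.5 M | 0.840 M |  | 80 min |

- green (time / min: J / %): 4.00: 1; 10.0: 7; 20.0: 19; 30.0: 24; 40.0: 33
- violet (time / min: J / %): 8.00: 3; 15.0: 7; 25.0: 14; 30.0: 15; 40.0: 21
- teal (time / min: J / %): 3.00: 0; 6.00: 1; 12.0: 0; 20.0: 2; 40.0: 2

(scatter of a reading: 2 percentage points)

- steps under discussion: D + L -> J; L <-> E; G + D -> L; L <-> X
- "hardly changes" means that all values lie within two and a half points (for a concentration: within two and a half percent of the largest)

- [J] at the end for zeta, delta, gamma, epsilon, alpha, in this order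
- the shape of the row from first to last (hardly changes / falls all the way / rises all the way / falls, then rises / rises, then falls)

After the lag I treated the material in green not yet J as one store emptying into J at a pace proportional to D, a pseudo-first-order decay while D barely moves. Between 20.0 min and 40.0 min that store fell from 81.0% to 67.0%, a decay of 0.00949 min⁻¹. I took green's D as the charge less one D per G and one per J at 30.0 min, which is 0.730 M. Dividing gave 0.0130 M⁻¹ min⁻¹, which I call the drain constant: the fraction of the store becoming J per minute per molar of D. It is a reading, carrying the scatter of 2 percentage points.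

Running on from green's 33% at that decay, I expected 0.0542 M of J in zeta. Alpha was charged with more G than D, as teal was, and teal's reading of J after 40.0 min came to 0.0260 M, so I expected the row to fall at its end.

The forecast gave 0.055 M, 0.097 M, 0.135 M, 0.065 M and 0.023 M, shape rises, then falls, holding that “a large G charge uses up D before L can react”. For zeta my figure was lower.

The flasks gave 0.0506 M, 0.0892 M, 0.127 M, 0.0777 M and 0.0282 M, shape rises, then falls. The forecast stood higher for gamma and lower for epsilon.

    D + L → J (k = 4.80 × 10⁻⁴ M⁻¹ s⁻¹)
    L ⇌ E (K = 0.280, k = 7.80 × 10⁻⁴ s⁻¹)
    G + D → L (k = 0.00390 M⁻¹ s⁻¹)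
    L ⇌ X (K = 0.930, k = 0.00240 s⁻¹)

In zeta at 80.0 min, L turned into J at 0.14 times the forward rate at which it turned into X, while L and X stood at 21.6% and 21.3%. At 3.66 min in zeta that ratio had been 0.16. Started from zeta's 29.7% of J at half time, with the mean of zeta's D at half time and at the end, the drain constant gives 51.2% at the end, where zeta stood at 50.6%. Started the same way from gamma's 19.0%, with gamma's own mean D, it gives 32.1%, where gamma stood at 31.8%.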